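# Proposed synthesis of CNP0151628.5 through an intramolecular 2-pyrone Diels–Alder reaction

## Structural features

The target is a cis-fused 1,2,4a,5,8,8a-hexahydronaphthalene: ring A (C1–C4, C4a, C8a) holds the C3=C4 double bond and ring B (C4a, C5–C8, C8a) the methyl-bearing C6=C7 double bond. The shared carbon C4a is quaternary and carries a free carboxylic acid. Its neighbours C5, which bears an (E)-2-(trans-4-carboxycyclohexyl)prop-1-enyl arm, and C8a are stereocentres, so three contiguous stereocentres meet at the ring fusion. C2 lies 1,4 to C4a across the ring-A alkene and bears the (2S)-6-methylhept-5-en-2-yl chain, whose stereocentre C1′ is bonded directly to C2. The configurations are C1′ S, C2 R, C4a R, C5 R and C8a R. H8a and the C2 chain are cis to the C4a carboxyl group, the C5 arm is trans to it, and the 1,4-disubstituted cyclohexane is the achiral trans isomer. Fragile points are the three acid-sensitive trisubstituted alkenes, the β,γ-unsaturated acid on a quaternary carbon, and C5–H, which is doubly allylic in the target and triply activated in open-chain precursors. The real difficulty is to build the congested quaternary C4a together with C5 and C8a, to relate them to the remote C2, and to leave C3=C4 exactly between C2 and C4a. The feature exploited is that C2, C3=C4, C4a and the carboxyl carbon of ring A are C6, C5=C4, C3 and C2 of a 2-pyrone. A vinyl group tethered to the pyrone can therefore bridge C4a and C2, close both rings at once, and leave the lactone carbonyl as the C4a acid.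

## Logic of the disconnections

26 ⇒ 25. The C2–H bond is exchanged for a C2–O bond to the C4a carboxyl group; no skeletal bond is cut. This lactone bridge turns ring A into the bicyclic core of a pyrone cycloadduct and ties C2 and C4a to one face, so C2 needs no separate control. The forward step must break the allylic C2–O bond with hydride entering at C2 and not at C4, from the face opposite to oxygen, and without loss of CO2 from the freed acid.

25 ⇒ 24. C4a–C8a and C1–C2 are cut in the retro-[4+2] sense. Rings A and B and three stereocentres disappear, and C5 is left as the only stereocentre of the ring region, on a flat heteroaromatic diene. The forward step must add an unactivated vinyl group below the temperature of CO2 loss, on the diene face set by C5, with the tether endo.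

24 ⇒ 23 ⇒ 22. The bond between the ring oxygen and C2 is cut to give the open-chain Z-enynoic acid 23, which comes from 22 by ester cleavage. The heterocycle is thereby reduced to a chain that can be assembled by coupling. The forward steps need Z geometry at C4a=C4, 6-endo rather than 5-exo closure, and ester removal without protic acid.

22 ⇒ 21 + 3. The sp–sp2 bond C3–C4 is cut. This is the convergent cut: it separates the half that carries C1′ from the half that carries C5. The coupling must retain the geometry of the enol sulfonate, and 3 must be configurationally pure.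

21 ⇒ 19. The one-carbon unit C4 is taken off C4a, which returns to a CH2 ester. α-Formylation and enol sulfonylation then put the vinyl electrophile cis to the ester. Enolisation must occur at C4a only, which is why the distal carboxyl is carried as a carboxylate at this stage.

19 (through 18) ⇒ 11 + 17. The C5–C6 bond is cut. Conjugate addition of an alkenyl nucleophile to the enoate β-carbon is the point at which a catalyst can set C5, and both alkenes on C5 arrive with fixed geometry. The addition must be 1,4 and not 1,6, must give R at C5, and must keep the Z geometry of the nucleophile.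

11 ⇒ 9 + 10, then 9 ⇒ 7 ⇒ 6 ⇒ 4. C5–C1″ is cut (alkenyl halide plus acrylate). Then C2″–CH3 and C1″–I are cut (carbometalation of an alkyne), C1″ is removed (one-carbon homologation of an aldehyde), and the oxidation level is adjusted. The forward steps must give E geometry, keep the trans ring, and tolerate the ester.

17 ⇒ 14 + 15, then 14 ⇒ 12. C7–C8 is cut, then C6–B and C7–Br. Syn addition to the alkyne and coupling with retention must deliver the Z alkene that later becomes C6=C7 of ring B.

3 ⇒ 1. Only a functional-group change is needed (CH2–CHO to C≡CH). The carbons that become C3 and C2 are already present and C1′ comes from the chiral pool. The forward step must not erode C1′.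

## Other disconnections considered

Alternative 1: The cut is C4–C4a, the last bond of ring A, made at the quaternary centre. In the forward sense the ring-B acid A2 carries C5, C8a and, on the C8a side chain, C2 and a Z-vinylsilane. After double silylation and anodic oxidation, the radical cation centred on C4a would be trapped by the silicon-bearing carbon C4, and loss of silicon would leave C3=C4 in A1.
- In its favour: the quaternary centre and the alkene are made in one event and silicon fixes the alkene position. On alkene placement it is better than the chosen plan, which depends on the site of hydride delivery. It needs no pressure equipment and has no gas extrusion to suppress.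
- Against it here: three other electron-rich alkenes are present and can intercept the radical cation or the later cation. The ring fusion is not enforced, because a six-membered closure onto C4a can give either fusion. Only C4a is created, so C5, C8a and C2 must all be set beforehand in A2.
- Comparison: the key step builds one ring, one bond and one stereocentre, against two rings, two bonds and three stereocentres in the chosen plan. A1 still needs deprotection and oxidation of the distal alcohol, so step economy is poorer.

Alternative 2: The cut is C7–C8. In the forward sense 9-BBN would add to the exocyclic C8a=C8 alkene of A4, placing boron on C8 and setting C8a. The B-alkyl Suzuki coupling with the Z-vinyl iodide under Pd(dppf)Cl2 would then close ring B to give A3.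
- In its favour: both halves are highly dependable, and the iodide fixes the geometry and position of C6=C7. In mechanistic predictability of the key step it is the equal or the better of the chosen plan.
- Against it here: A4 must already contain ring A with the quaternary C4a and the adjacent C5, so the hardest part of the molecule is solved elsewhere. Cis fusion depends on 9-BBN approaching C8a from the ester face. The hindered C4a methyl ester of A3 must be cleaved at the end, where the chosen plan releases the free acid directly.
- Comparison: the key step builds one ring, one bond and one stereocentre, and the route to A4 would be longer than the route to 24.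

Alternative 3: The cut is C5–C6. In the forward sense acid would ionise the allylic alcohol of A6 to the C5–C1″–C2″ allyl cation. The vinylsilane on the C8 arm would attack C5 through its silicon-bearing carbon, and loss of silicon would leave C6=C7 in A5.
- In its favour: ring B and C5 are formed together, silicon fixes the alkene (equal to the chosen plan on this point), and neither metal nor pressure is needed.
- Against it here: the arm alkene becomes part of the cation and can lose its E geometry. The trisubstituted alkenes elsewhere are exposed to cationic conditions. The configuration of C5 rests on the facial bias of a cation next to a quaternary centre.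
- Comparison: in A5 both carboxyl groups are still silyl-protected alcohols, one of them neopentyl, so several deprotection and oxidation steps remain where the chosen plan needs one step. The chosen plan sets C5 under catalyst control before any ring is made and is therefore better in stereochemical security and step economy.

Key step: step 13

## Remarks on the chemistry

- Remark 1: ring carbons keep their decalin locants in all intermediates; C1′ is the chain stereocentre on C2, and C1″ and C2″ are the arm alkene carbons.
- Remark 2: the configurations of the planned cycloaddition precursor and cycloadduct were checked against the target and needed no correction: C5 R is carried through, the endo adduct has H8a cis to the lactone carbonyl, and inversion at C2 gives 2R.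
- Remark 3: two design changes are made to the precursor. The distal carboxyl is carried as the free acid from step 8 on, which removes an ester differentiation and the final saponification. The cycloaddition is run under pressure at 40 °C so that the adduct stays below the temperature of CO2 loss.
- Remark 4: (S)-citronellal of high enantiomeric purity and propyne as a commercial solution are assumed.

## Route

Step 1
Reactants: 1 (S)-citronellal
Product: 3 (3S)-3,7-dimethyloct-6-en-1-yne, via enol nonaflate 2 (not isolated)
Conditions: n-C4F9SO2F (1.1 equiv), P2-Et phosphazene base (2.3 equiv), DMF, −20 °C → rt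
Reagents that add atoms: none
Why: O-sulfonylation of the aldehyde enolate and base-induced β-elimination of nonaflate (one-pot aldehyde-to-alkyne dehydration) should give the terminal alkyne with all ten carbons; C3 is not a reacting centre and the acetylide formed with excess base protects the propargylic C–H, so the S configuration should be kept.

Step 2
Reactants: 4 trans-4-(methoxycarbonyl)cyclohexane-1-carboxylic acid
Product: 6 methyl trans-4-formylcyclohexane-1-carboxylate, via acid chloride 5 (not isolated)
Conditions: (COCl)2, cat. DMF, CH2Cl2, 0 °C → rt; evaporate; LiAlH(Ot-Bu)3 (1.05 equiv), THF, −78 °C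
Reagents that add atoms: none
Why: Reduction of an acid chloride with the hindered hydride LiAlH(Ot-Bu)3 stops at the aldehyde and leaves the methyl ester alone; no base is present, so the trans relationship should be kept.

Step 3
Reactants: 6 methyl trans-4-formylcyclohexane-1-carboxylate
Product: 7 methyl trans-4-ethynylcyclohexane-1-carboxylate
Conditions: dimethyl (1-diazo-2-oxopropyl)phosphonate, K2CO3, MeOH, 0 °C → rt
Reagents that add atoms: dimethyl (1-diazo-2-oxopropyl)phosphonate, CC(=O)C(=[N+]=[N-])P(=O)(OC)OC
Why: Seyferth–Gilbert homologation in the Ohira–Bestmann form adds one carbon (the future C1″) and gives the terminal alkyne; methanol makes ester exchange degenerate, and low temperature with both substituents equatorial should hold the trans configuration.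

Step 4
Reactants: 7 methyl trans-4-ethynylcyclohexane-1-carboxylate
Product: 9 methyl trans-4-[(E)-1-iodoprop-1-en-2-yl]cyclohexane-1-carboxylate, via alkenylalane 8 (not isolated)
Conditions: Me3Al (2.5 equiv), Cp2ZrCl2 (0.2 equiv), H2O (1 equiv), CH2Cl2, −20 °C; then I2, THF, −30 → 0 °C
Reagents that add atoms: trimethylaluminium, C[Al](C)C; iodine, II
Why: Zirconium-catalysed Negishi carboalumination adds CH3 and Al syn with methyl on the internal carbon, and iodinolysis goes with retention, which fixes the E geometry of the arm (iodine trans to the ring); the water-accelerated variant is cold and fast enough to spare the ester.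

Step 5
Reactants: 9 methyl trans-4-[(E)-1-iodoprop-1-en-2-yl]cyclohexane-1-carboxylate; 10 tert-butyl acrylate
Product: 11 tert-butyl (2E,4E)-5-[trans-4-(methoxycarbonyl)cyclohexyl]hexa-2,4-dienoate
Conditions: Pd(OAc)2 (5 mol %), K2CO3, n-Bu4NCl, DMF, 50 °C
Reagents that add atoms: none
Why: Heck reaction; syn insertion of the acrylate into the alkenyl–palladium bond and syn β-hydride elimination should give the 2E alkene, while the 4E geometry of the iodide is retained.

Step 6
Reactants: 12 propyne
Product: 14 2-[(1Z)-2-bromoprop-1-en-1-yl]-4,4,5,5-tetramethyl-1,3,2-dioxaborolane, via alkenyldibromoborane 13 (not isolated)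
Conditions: BBr3, CH2Cl2, −78 °C → rt; then pinacol, −78 °C → rt
Reagents that add atoms: boron tribromide, BrB(Br)Br; pinacol, CC(C)(O)C(C)(C)O
Why: syn-Bromoboration of the terminal alkyne places boron on the terminal and bromine on the internal carbon, cis to each other; immediate esterification with pinacol should freeze the Z geometry.

Step 7
Reactants: 14 2-[(1Z)-2-bromoprop-1-en-1-yl]-4,4,5,5-tetramethyl-1,3,2-dioxaborolane; 15 allyl bromide
Product: 17 2-[(1Z)-2-methylpenta-1,4-dien-1-yl]-4,4,5,5-tetramethyl-1,3,2-dioxaborolane, via allylzinc bromide 16 (not isolated)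
Conditions: Zn dust, THF, 0 °C (15 to 16); then 14, Pd(t-Bu3P)2 (2 mol %), THF, rt
Reagents that add atoms: none
Why: Negishi coupling replaces bromine by allyl with retention, so the allyl group ends cis to boron (Z, the future cis relation of C5 and C8); the pinacol boronate is inert in the absence of base.

Step 8
Reactants: 11 tert-butyl (2E,4E)-5-[trans-4-(methoxycarbonyl)cyclohexyl]hexa-2,4-dienoate; 17 2-[(1Z)-2-methylpenta-1,4-dien-1-yl]-4,4,5,5-tetramethyl-1,3,2-dioxaborolane
Product: 19 tert-butyl (3R,4Z)-3-[(1E)-2-(trans-4-carboxycyclohexyl)prop-1-en-1-yl]-5-methylocta-4,7-dienoate, via diester 18 (not isolated)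
Conditions: [Rh(OH)((S)-BINAP)]2 (2.5 mol %), KOH (1 equiv), dioxane–H2O 10:1, 60 °C; then LiOH·H2O, MeOH, rt; aq. HCl to pH 3
Reagents that add atoms: lithium hydroxide monohydrate, [Li+].[OH-].O
Why: Hayashi–Miyaura reaction: the alkenylrhodium species formed by transmetalation (with retention of Z) inserts the enoate at C3, the future C5, and the fully substituted diene terminus should disfavour 1,6-addition. The (S)-ligand is expected to bind the E-enoate on the face that is si at the α-carbon, which gives 3R. The same aqueous base then cleaves only the unhindered methyl ester, the tert-butyl ester being inert.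

Step 9
Reactants: 19 tert-butyl (3R,4Z)-3-[(1E)-2-(trans-4-carboxycyclohexyl)prop-1-en-1-yl]-5-methylocta-4,7-dienoate
Product: 21 tert-butyl (2Z)-2-[(2E,4R,5Z)-2-(trans-4-carboxycyclohexyl)-6-methylnona-2,5,8-trien-4-yl]-3-[(trifluoromethanesulfonyl)oxy]prop-2-enoate, via formyl ester enolate 20 (not isolated)
Conditions: LDA (2.2 equiv), THF, −78 °C; HCO2CH2CF3 (1.3 equiv), −78 → −40 °C; N-(5-chloropyridin-2-yl)triflimide (1.4 equiv), −78 → 0 °C
Reagents that add atoms: 2,2,2-trifluoroethyl formate, O=COCC(F)(F)F; N-(5-chloropyridin-2-yl)-1,1,1-trifluoro-N-(trifluoromethanesulfonyl)methanesulfonamide, O=S(=O)(N(c1ccc(Cl)cn1)S(=O)(=O)C(F)(F)F)C(F)(F)F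
Why: The first equivalent of base makes the lithium carboxylate of the distal acid, which is not enolised further, so the second equivalent enolises only the tert-butyl ester. Crossed Claisen formylation gives the chelated enolate of the α-formyl ester, and O-sulfonylation of this U-shaped chelate should place the triflate cis to the ester (Z). The stereocentre is β to the ester and is not touched.

Step 10
Reactants: 21 tert-butyl (2Z)-2-[(2E,4R,5Z)-2-(trans-4-carboxycyclohexyl)-6-methylnona-2,5,8-trien-4-yl]-3-[(trifluoromethanesulfonyl)oxy]prop-2-enoate; 3 (3S)-3,7-dimethyloct-6-en-1-yne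
Product: 22 tert-butyl (2Z,6S)-2-[(2E,4R,5Z)-2-(trans-4-carboxycyclohexyl)-6-methylnona-2,5,8-trien-4-yl]-6,10-dimethylundeca-2,9-dien-4-ynoate
Conditions: Pd(PPh3)4 (5 mol %), CuI (10 mol %), i-Pr2NH, THF, rt
Reagents that add atoms: none
Why: Sonogashira coupling of the alkenyl triflate goes with retention at the sp2 carbon, so the alkyne ends cis to the ester as lactonisation requires; the amine keeps the distal acid as its salt and no stereocentre is involved.

Step 11
Reactants: 22 tert-butyl (2Z,6S)-2-[(2E,4R,5Z)-2-(trans-4-carboxycyclohexyl)-6-methylnona-2,5,8-trien-4-yl]-6,10-dimethylundeca-2,9-dien-4-ynoate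
Product: 23 (2Z,6S)-2-[(2E,4R,5Z)-2-(trans-4-carboxycyclohexyl)-6-methylnona-2,5,8-trien-4-yl]-6,10-dimethylundeca-2,9-dien-4-ynoic acid
Conditions: TMSOTf (4 equiv), 2,6-lutidine (6 equiv), CH2Cl2, 0 °C; then pH 4 buffer
Reagents that add atoms: none
Why: Silyl triflate-mediated cleavage of the tert-butyl ester (loss of isobutene) under lutidine buffering avoids the protic acid that would attack the trisubstituted alkenes and the 1,4-diene; the transient silyl esters hydrolyse on work-up.

Step 12
Reactants: 23 (2Z,6S)-2-[(2E,4R,5Z)-2-(trans-4-carboxycyclohexyl)-6-methylnona-2,5,8-trien-4-yl]-6,10-dimethylundeca-2,9-dien-4-ynoic acid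
Product: 24 trans-4-[(2E,4R,5Z)-6-methyl-4-{6-[(2S)-6-methylhept-5-en-2-yl]-2-oxo-2H-pyran-3-yl}nona-2,5,8-trien-2-yl]cyclohexane-1-carboxylic acid
Conditions: ZnBr2 (0.3 equiv), THF, rt
Reagents that add atoms: none
Why: Zinc-promoted 6-endo-dig lactonisation of a (Z)-2-en-4-ynoic acid: the carboxylate adds to the distal alkyne carbon and protonation gives the aromatic 2-pyrone; ZnBr2 is the promoter that favours this mode over 5-exo closure, and the remote acid is a spectator.

Step 13
Reactants: 24 trans-4-[(2E,4R,5Z)-6-methyl-4-{6-[(2S)-6-methylhept-5-en-2-yl]-2-oxo-2H-pyran-3-yl}nona-2,5,8-trien-2-yl]cyclohexane-1-carboxylic acid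
Product: 25 (2R,4aR,5R,8aS)-5-[(1E)-2-(trans-4-carboxycyclohexyl)prop-1-en-1-yl]-2-hydroxy-7-methyl-2-[(2S)-6-methylhept-5-en-2-yl]-1,2,4a,5,8,8a-hexahydronaphthalene-4a-carboxylic acid 4a,2-lactone (bridged 2-oxabicyclo[2.2.2]oct-5-en-3-one)
Conditions: 13 kbar, CH2Cl2 (0.02 M), BHT (1 mol %), 40 °C
Reagents that add atoms: none
Why: The pyrone is a locked s-cis diene and the terminal vinyl group the dienophile in a concerted, suprafacial, asynchronous [4+2] addition; the closest known reaction type is the intramolecular Diels–Alder reaction of 2-pyrones with tethered unactivated alkenes under pressure or mild heating, which gives isolable bridged lactones. Ring A closes by the two new bonds C4a–C8a and C1–C2 across pyrone C3 and C6, and ring B closes in the fused mode as a six-membered ring through the four-atom tether C5–C6=C7–C8 when C4a–C8a forms. C4a and C2 are set together because the lactone can bridge only one face of ring A. The diene face is chosen by C5, whose hydrogen lies in the pyrone plane beside the lactone carbonyl to relieve 1,3-allylic strain, so the tether is below and the arm above the ring. C8a follows from the endo-tether geometry with C8 under C4–C5 of the pyrone, the arrangement that keeps both large C5 substituents beside the small C4–H, and it places H8a cis to the carboxyl carbon. Chemoselectivity rests on reach: the two alkenes on C5 are one atom from the diene and the prenyl alkene would have to form a five-membered ring at the substituted C6 terminus, so only the vinyl group can span C3 and C6 without strain. Pressure accelerates the addition through its negative activation volume and disfavours retro-[4+2] loss of CO2, which must not occur because the lactone carbonyl is the future C4a acid.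

Step 14
Reactants: 25 the bridged lactone from step 13
Product: 26 (2R,4aR,5R,8aR)-5-[(1E)-2-(trans-4-carboxycyclohexyl)prop-1-en-1-yl]-7-methyl-2-[(2S)-6-methylhept-5-en-2-yl]-1,2,4a,5,8,8a-hexahydronaphthalene-4a-carboxylic acid (CNP0151628.5)
Conditions: Pd2(dba)3 (2.5 mol %), n-Bu3P (10 mol %), HCO2NH4 (6 equiv), dioxane, 60 °C
Reagents that add atoms: none
Why: Palladium-catalysed formate hydrogenolysis of an allylic ester: zerovalent palladium ionises the strained tertiary allylic C2–O bond anti to the carboxylate, and formate on palladium loses CO2 to give a hydride that passes from the metal to C2. Hydrogen therefore enters on the face opposite to the departed oxygen (net inversion, 2R), and C2 is favoured over C4 because it is the more substituted terminus and C4 is shielded by the quaternary C4a. C3=C4 stays in place and nothing in the medium can move it.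

## Compound list

1 | (S)-citronellal, (3S)-3,7-dimethyloct-6-enal | CC(C)=CCC[C@H](C)CC=O | starting material
2 | (3S)-3,7-dimethylocta-1,6-dien-1-yl nonafluorobutane-1-sulfonate (E/Z mixture) | CC(C)=CCC[C@H](C)C=COS(=O)(=O)C(F)(F)C(F)(F)C(F)(F)C(F)(F)F | intermediate
3 | (3S)-3,7-dimethyloct-6-en-1-yne | CC(C)=CCC[C@H](C)C#C | intermediate
4 | trans-4-(methoxycarbonyl)cyclohexane-1-carboxylic acid | COC(=O)[C@H]1CC[C@H](C(=O)O)CC1 | starting material
5 | methyl trans-4-(chlorocarbonyl)cyclohexane-1-carboxylate | COC(=O)[C@H]1CC[C@H](C(=O)Cl)CC1 | intermediate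
6 | methyl trans-4-formylcyclohexane-1-carboxylate | COC(=O)[C@H]1CC[C@H](C=O)CC1 | intermediate
7 | methyl trans-4-ethynylcyclohexane-1-carboxylate | COC(=O)[C@H]1CC[C@H](C#C)CC1 | intermediate
8 | methyl trans-4-[(E)-1-(dimethylalumanyl)prop-1-en-2-yl]cyclohexane-1-carboxylate | COC(=O)[C@H]1CC[C@H](/C(C)=C/[Al](C)C)CC1 | intermediate
9 | methyl trans-4-[(E)-1-iodoprop-1-en-2-yl]cyclohexane-1-carboxylate | COC(=O)[C@H]1CC[C@H](/C(C)=C/I)CC1 | intermediate
10 | tert-butyl acrylate | C=CC(=O)OC(C)(C)C | starting material
11 | tert-butyl (2E,4E)-5-[trans-4-(methoxycarbonyl)cyclohexyl]hexa-2,4-dienoate | CC(C)(C)OC(=O)/C=C/C=C(\C)[C@H]1CC[C@H](C(=O)OC)CC1 | intermediate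
12 | propyne | CC#C | starting material
13 | dibromo[(1Z)-2-bromoprop-1-en-1-yl]borane | C/C(Br)=C/B(Br)Br | intermediate
14 | 2-[(1Z)-2-bromoprop-1-en-1-yl]-4,4,5,5-tetramethyl-1,3,2-dioxaborolane | C/C(Br)=C/B1OC(C)(C)C(C)(C)O1 | intermediate
15 | allyl bromide | C=CCBr | starting material
16 | allylzinc bromide | C=CC[Zn]Br | intermediate
17 | 2-[(1Z)-2-methylpenta-1,4-dien-1-yl]-4,4,5,5-tetramethyl-1,3,2-dioxaborolane | C=CC/C(C)=C\B1OC(C)(C)C(C)(C)O1 | intermediate
18 | tert-butyl (3R,4Z)-3-{(1E)-2-[trans-4-(methoxycarbonyl)cyclohexyl]prop-1-en-1-yl}-5-methylocta-4,7-dienoate | CC(C)(C)OC(=O)C[C@@H](/C=C(\C)[C@H]1CC[C@H](C(=O)OC)CC1)/C=C(C)\CC=C | intermediate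
19 | tert-butyl (3R,4Z)-3-[(1E)-2-(trans-4-carboxycyclohexyl)prop-1-en-1-yl]-5-methylocta-4,7-dienoate | CC(C)(C)OC(=O)C[C@@H](/C=C(\C)[C@H]1CC[C@H](C(=O)O)CC1)/C=C(C)\CC=C | intermediate
20 | tert-butyl (2Z)-2-[(2E,4R,5Z)-2-(trans-4-carboxycyclohexyl)-6-methylnona-2,5,8-trien-4-yl]-3-hydroxyprop-2-enoate (enol form of the α-formyl ester, present as its dilithium salt) | CC(C)(C)OC(=O)/C(=C\O)[C@@H](/C=C(\C)[C@H]1CC[C@H](C(=O)O)CC1)/C=C(C)\CC=C | intermediate
21 | tert-butyl (2Z)-2-[(2E,4R,5Z)-2-(trans-4-carboxycyclohexyl)-6-methylnona-2,5,8-trien-4-yl]-3-[(trifluoromethanesulfonyl)oxy]prop-2-enoate | CC(C)(C)OC(=O)/C(=C\OS(=O)(=O)C(F)(F)F)[C@@H](/C=C(\C)[C@H]1CC[C@H](C(=O)O)CC1)/C=C(C)\CC=C | intermediate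
22 | tert-butyl (2Z,6S)-2-[(2E,4R,5Z)-2-(trans-4-carboxycyclohexyl)-6-methylnona-2,5,8-trien-4-yl]-6,10-dimethylundeca-2,9-dien-4-ynoate | CC(C)(C)OC(=O)/C(=C\C#C[C@@H](C)CCC=C(C)C)[C@@H](/C=C(\C)[C@H]1CC[C@H](C(=O)O)CC1)/C=C(C)\CC=C | intermediate
23 | (2Z,6S)-2-[(2E,4R,5Z)-2-(trans-4-carboxycyclohexyl)-6-methylnona-2,5,8-trien-4-yl]-6,10-dimethylundeca-2,9-dien-4-ynoic acid | OC(=O)/C(=C\C#C[C@@H](C)CCC=C(C)C)[C@@H](/C=C(\C)[C@H]1CC[C@H](C(=O)O)CC1)/C=C(C)\CC=C | intermediate
24 | trans-4-[(2E,4R,5Z)-6-methyl-4-{6-[(2S)-6-methylhept-5-en-2-yl]-2-oxo-2H-pyran-3-yl}nona-2,5,8-trien-2-yl]cyclohexane-1-carboxylic acid (cycloaddition precursor) | CC(C)=CCC[C@H](C)C1=CC=C(C(=O)O1)[C@@H](/C=C(\C)[C@H]2CC[C@H](C(=O)O)CC2)/C=C(C)\CC=C | intermediate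
25 | (2R,4aR,5R,8aS) bridged lactone: 4a,2-lactone of 5-[(1E)-2-(trans-4-carboxycyclohexyl)prop-1-en-1-yl]-2-hydroxy-7-methyl-2-[(2S)-6-methylhept-5-en-2-yl]-1,2,4a,5,8,8a-hexahydronaphthalene-4a-carboxylic acid | CC(C)=CCC[C@H](C)[C@@]13C=C[C@]2(C(=O)O3)[C@@H](CC(C)=C[C@@H]2/C=C(\C)[C@H]2CC[C@H](C(=O)O)CC2)C1 | intermediate
26 | (2R,4aR,5R,8aR)-5-[(1E)-2-(trans-4-carboxycyclohexyl)prop-1-en-1-yl]-7-methyl-2-[(2S)-6-methylhept-5-en-2-yl]-1,2,4a,5,8,8a-hexahydronaphthalene-4a-carboxylic acid | CC(C)=CCC[C@H](C)[C@@H]1C=C[C@]2(C(=O)O)[C@@H](CC(C)=C[C@@H]2/C=C(\C)[C@H]2CC[C@H](C(=O)O)CC2)C1 | target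

## Step count and least certain steps

Total: 14 steps. Longest linear sequence: 11 steps from 4 (steps 2, 3, 4, 5, 8, 9, 10, 11, 12, 13, 14).

Step 13 (key step). The most likely failure is that the unactivated vinyl group adds too slowly in the window in which the bridged lactone survives. Any extra heating then costs CO2 by retro-cycloaddition and weakens the allylic-strain and endo bias, so that the exo (trans-fused) adduct grows in. Fallback, setting out from 22 and returning at 26: iodolactonisation of the enynoate ester (I2, NaHCO3, MeCN, rt; 6-endo attack of the ester carbonyl on the iodonium ion, loss of the tert-butyl group) should give the 5-iodo-2-pyrone acid F1. 5-Halo-2-pyrones are known to be markedly more reactive dienes, so mild heating (toluene, 70–80 °C) or lower pressure should give the iodinated bridged lactone F2. Treatment with excess HCO2NH4 and Pd2(dba)3/n-Bu3P should then remove the vinylic iodine and open the allylic lactone in one operation to give 26.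

Step 8. The hindered, β,β-disubstituted alkenylboronate may transmetalate slowly and protodeboronate, 1,6-addition to the dienoate may compete, and the level of enantioface discrimination for a dienoate is not secured. Fallback with auxiliary control, setting out from 9 and 17 and returning at 18, which is then saponified to 19 as in step 8:
- Heck reaction of 9 with acrylic acid gives the dienoic acid F3.
- Mixed-anhydride acylation (PivCl, Et3N; then (4S)-4-phenyl-1,3-oxazolidin-2-one, LiCl) gives the imide F4.
- 17 is converted with retention into the alkenyl iodide F5 (aq. NaOH, then I2).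
- F5 is turned into the cuprate (t-BuLi; MgBr2·OEt2; CuBr·SMe2) and added to F4 at −78 → −20 °C. Attack on the magnesium-chelated s-cis enoyl unit anti to phenyl is the same si-face attack and should give the 3R adduct F6.
- LiOH/H2O2 releases the acid F7 and the auxiliary.
- Boc2O, DMAP and t-BuOH give 18.

Step 14. The π-allyl intermediate carries a carboxylate on the carbon next to the allyl terminus and anti to palladium, so Grob-type loss of CO2 to a cyclohexadiene can compete with hydride transfer. Hydride delivery at C4 is the second risk. Fallback that removes the free carboxylate, setting out from 25 and returning at 26: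
- Methanolysis of the strained lactone (NaOMe, MeOH, 0 °C) gives the hydroxy ester F8, with oxygen still on C2 and a methyl ester on C4a.
- LiHMDS and ClCO2Me give the tertiary allylic methyl carbonate F9; the distal mixed anhydride is hydrolysed on work-up.
- The same Pd2(dba)3/n-Bu3P/HCO2NH4 hydrogenolysis, now unable to fragment, should give the C4a methyl ester F10 with inversion at C2.
- Hydrolysis of the hindered ester (LiOH, aqueous dioxane, 90 °C; no α-hydrogen, so the alkene cannot migrate) gives 26.

Step 1. The strong phosphazene base may equilibrate the product alkyne with its allene through the propargylic C–H and erode the configuration at C3, the future C1′. Fallback that separates sulfonylation from elimination, setting out from 1 and returning at 3: Tf2O and 2,6-di-tert-butyl-4-methylpyridine in CH2Cl2 give the isolable enol triflate F11. Elimination with LDA (2.2 equiv, THF, −78 °C) forms the lithium acetylide irreversibly at a temperature at which propargyl–allenyl exchange is not accessible, and protonation gives 3.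

## Further compounds

F1 | step 13 | trans-4-[(2E,4R,5Z)-4-{5-iodo-6-[(2S)-6-methylhept-5-en-2-yl]-2-oxo-2H-pyran-3-yl}-6-methylnona-2,5,8-trien-2-yl]cyclohexane-1-carboxylic acid | CC(C)=CCC[C@H](C)C1=C(I)C=C(C(=O)O1)[C@@H](/C=C(\C)[C@H]2CC[C@H](C(=O)O)CC2)/C=C(C)\CC=C
F2 | step 13 | 3-iodo analogue of bridged lactone 25 (iodine on C3 of the C3=C4 bridge, all stereocentres as in 25) | CC(C)=CCC[C@H](C)[C@@]13C(I)=C[C@]2(C(=O)O3)[C@@H](CC(C)=C[C@@H]2/C=C(\C)[C@H]2CC[C@H](C(=O)O)CC2)C1
F3 | step 8 | (2E,4E)-5-[trans-4-(methoxycarbonyl)cyclohexyl]hexa-2,4-dienoic acid | COC(=O)[C@H]1CC[C@H](/C(C)=C/C=C/C(=O)O)CC1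
F4 | step 8 | (4S)-3-{(2E,4E)-5-[trans-4-(methoxycarbonyl)cyclohexyl]hexa-2,4-dienoyl}-4-phenyl-1,3-oxazolidin-2-one | COC(=O)[C@H]1CC[C@H](/C(C)=C/C=C/C(=O)N2[C@@H](c3ccccc3)COC2=O)CC1
F5 | step 8 | (1Z)-1-iodo-2-methylpenta-1,4-diene | C=CC/C(C)=C\I
F6 | step 8 | (4S)-3-[(3R,4Z)-3-{(1E)-2-[trans-4-(methoxycarbonyl)cyclohexyl]prop-1-en-1-yl}-5-methylocta-4,7-dienoyl]-4-phenyl-1,3-oxazolidin-2-one | COC(=O)[C@H]1CC[C@H](/C(C)=C/[C@H](CC(=O)N2[C@@H](c3ccccc3)COC2=O)/C=C(C)\CC=C)CC1
F7 | step 8 | (3R,4Z)-3-{(1E)-2-[trans-4-(methoxycarbonyl)cyclohexyl]prop-1-en-1-yl}-5-methylocta-4,7-dienoic acid | COC(=O)[C@H]1CC[C@H](/C(C)=C/[C@H](CC(=O)O)/C=C(C)\CC=C)CC1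
F8 | step 14 | hydroxy ester from methanolysis of 25: C4a methyl ester, tertiary allylic alcohol on C2 (configuration of 25), distal acid free | CC(C)=CCC[C@H](C)[C@@]1(O)C=C[C@]2(C(=O)OC)[C@@H](CC(C)=C[C@@H]2/C=C(\C)[C@H]2CC[C@H](C(=O)O)CC2)C1
F9 | step 14 | C2 methyl carbonate of F8 | CC(C)=CCC[C@H](C)[C@@]1(OC(=O)OC)C=C[C@]2(C(=O)OC)[C@@H](CC(C)=C[C@@H]2/C=C(\C)[C@H]2CC[C@H](C(=O)O)CC2)C1
F10 | step 14 | C4a methyl ester of 26 (distal acid free) | CC(C)=CCC[C@H](C)[C@@H]1C=C[C@]2(C(=O)OC)[C@@H](CC(C)=C[C@@H]2/C=C(\C)[C@H]2CC[C@H](C(=O)O)CC2)C1
F11 | step 1 | (3S)-3,7-dimethylocta-1,6-dien-1-yl trifluoromethanesulfonate (E/Z mixture) | CC(C)=CCC[C@H](C)C=COS(=O)(=O)C(F)(F)F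
A1 | alternative 1 | cis-decalin C4a acid with distal tert-butyldimethylsilyl ether (product of the anodic coupling) | CC(C)=CCC[C@H](C)[C@@H]1C=C[C@]2(C(=O)O)[C@@H](CC(C)=C[C@@H]2/C=C(\C)[C@H]2CC[C@H](CO[Si](C)(C)C(C)(C)C)CC2)C1
A2 | alternative 1 | ring-B carboxylic acid with the C8a side chain carrying C2 and a Z-vinylsilane (C4a configuration not specified) | CC(C)=CCC[C@H](C)[C@H](/C=C\[Si](C)(C)C)C[C@@H]1CC(C)=C[C@H](/C=C(\C)[C@H]2CC[C@H](CO[Si](C)(C)C(C)(C)C)CC2)C1C(=O)O
A3 | alternative 2 | dimethyl ester of 26 (product of the hydroboration and B-alkyl Suzuki closure) | CC(C)=CCC[C@H](C)[C@@H]1C=C[C@]2(C(=O)OC)[C@@H](CC(C)=C[C@@H]2/C=C(\C)[C@H]2CC[C@H](C(=O)OC)CC2)C1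
A4 | alternative 2 | ring-A ester with exocyclic C8a=C8 methylene and a Z-vinyl iodide at C7 | CC(C)=CCC[C@H](C)[C@@H]1C=C[C@@](C(=O)OC)([C@@H](/C=C(\C)[C@H]2CC[C@H](C(=O)OC)CC2)/C=C(C)\I)C(=C)C1
A5 | alternative 3 | cis-decalin bis(tert-butyldimethylsilyl) ether (product of the cation cyclisation) | CC(C)=CCC[C@H](C)[C@@H]1C=C[C@]2(CO[Si](C)(C)C(C)(C)C)[C@@H](CC(C)=C[C@@H]2/C=C(\C)[C@H]2CC[C@H](CO[Si](C)(C)C(C)(C)C)CC2)C1
A6 | alternative 3 | ring-A compound with a C5 allylic alcohol (either epimer) and a Z-vinylsilane on the C8 arm | CC(C)=CCC[C@H](C)[C@@H]1C=C[C@@](CO[Si](C)(C)C(C)(C)C)(C(O)/C=C(\C)[C@H]2CC[C@H](CO[Si](C)(C)C(C)(C)C)CC2)[C@@H](C/C(C)=C\[Si](C)(C)C)C1
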